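**Retrosynthetic overview**

1. Atom labels: ring A = C1–C2–C3–C4–C5–C10 (C4 carries CH3 and the C19 carboxyl, C5 carries H and the C6 carboxyl, C10 carries the C20 methyl and C9); the bicyclo[3.2.1]octanone is C8(C7HO)–C9–C11–C12(=O)–C13–C14 with the bridge C15–C16(=C17H2).
2. The cis-diacid comes from its cyclic anhydride (water). The C9–C10 bond comes from a Giese addition of the ring-A tertiary C10 radical (from a bromide) to the β-carbon C9 of a bicyclic enone aldehyde; the anhydride ring steers C10 and the C15–C16 bridge steers C9.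
3. Ring A is made as a cycloheptenone and contracted. The feature used is the ring-A methine C5 that carries the exocyclic carboxyl carbon C6, lies between the quaternary carbons C4 and C10, and is cis to the C19 carboxyl on C4. C6 is the former ring ketone, C5 the former diazo carbon, C10 the migrating vinyl carbon, and the C19 carboxylate captures the ketene (Wolff contraction with anhydride closure).
4. The diazo cycloheptenone comes from 3-methylcyclohept-2-enone: C4 by asymmetric conjugate arylation (phenyl is the latent C19 carboxyl), C20 by enolate methylation, then dehydrogenation and diazo transfer.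
5. The bicyclic enone comes from an asymmetric Diels–Alder reaction (cyclohexene, C8), a gold-catalysed 5-exo-dig closure (five-membered ring, C13) and dehydrogenation. Ring order: seven-membered ring (bought) → ring A plus anhydride ring (key step); cyclohexene → bicyclo[3.2.1]octane; union at C9–C10; anhydride opening.

Key step: step 7

Remark: 3-methylcyclohept-2-en-1-one (1) is taken as a purchasable compound; the C-atom labels of the first overview line are used throughout.

**Route**

Step 1
Reactants: 1 3-methylcyclohept-2-en-1-one; 2 phenylboronic acid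
Product: 3 (3R)-3-methyl-3-phenylcycloheptan-1-one
Conditions: Pd(OCOCF3)2 (5 mol%), (S)-4-tert-butyl-2-(pyridin-2-yl)-4,5-dihydrooxazole (6 mol%), NH4PF6 (30 mol%), H2O (5 equiv), ClCH2CH2Cl, 40 °C
Reagents that add atoms: none
Why: Palladium-catalysed asymmetric conjugate addition of an arylboronic acid to a β-methyl cyclic enone; the pyridine–oxazoline ligand controls the enone face and so sets the C4 quaternary centre (the (S)-ligand is expected to give the (R)-ketone by analogy with six-membered enones; otherwise its antipode is used).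

Step 2
Reactants: 3 (3R)-3-methyl-3-phenylcycloheptan-1-one
Product: 4 (1R)-1-methyl-3-oxocycloheptane-1-carboxylic acid
Conditions: RuCl3·xH2O (5 mol%), NaIO4 (15 equiv), CCl4/MeCN/H2O, 25 °C
Reagents that add atoms: sodium periodate, [Na+].[O-]I(=O)(=O)=O; water, O
Why: RuO4 arene degradation (catalytic RuCl3 with NaIO4 as terminal oxidant) should burn the phenyl ring down to its ipso carbon, which becomes the C19 carboxyl, without touching the quaternary centre.

Step 3
Reactants: 4 (1R)-1-methyl-3-oxocycloheptane-1-carboxylic acid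
Product: 5 2-(trimethylsilyl)ethyl (1R)-1-methyl-3-oxocycloheptane-1-carboxylate
Conditions: Me3SiCH2CH2OH, N,N'-dicyclohexylcarbodiimide, DMAP (cat.), CH2Cl2, 0 °C to 25 °C
Reagents that add atoms: 2-(trimethylsilyl)ethanol, C[Si](C)(C)CCO
Why: Steglich esterification should mask the acid as a fluoride-labile ester that survives the enolate chemistry of steps 4 to 6.

Step 4
Reactants: 5 2-(trimethylsilyl)ethyl (1R)-1-methyl-3-oxocycloheptane-1-carboxylate
Product: 6 2-(trimethylsilyl)ethyl (1R)-1,4-dimethyl-3-oxocycloheptane-1-carboxylate (both C4 epimers)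
Conditions: LiN(i-Pr)2, THF, −78 °C; MeI, −78 to −20 °C
Reagents that add atoms: iodomethane, CI
Why: Kinetic enolate alkylation: the amide base should deprotonate the open C10 methylene and not the neopentyl C5 methylene, and methylation brings in C20; the new centre is a mixture that step 5 erases.

Step 5
Reactants: 6 2-(trimethylsilyl)ethyl (1R)-1,4-dimethyl-3-oxocycloheptane-1-carboxylate
Product: 7 2-(trimethylsilyl)ethyl (1R)-1,4-dimethyl-3-oxocyclohept-4-ene-1-carboxylate
Conditions: IBX (2.5 equiv), DMSO/toluene, 70 °C
Reagents that add atoms: none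
Why: IBX dehydrogenation of a ketone to an enone can only run toward C10–C1 because C4 carries no hydrogen, so the 2-methyl enone should form.

Step 6
Reactants: 7 2-(trimethylsilyl)ethyl (1R)-1,4-dimethyl-3-oxocyclohept-4-ene-1-carboxylate
Product: 9 2-(trimethylsilyl)ethyl (1R)-2-diazo-1,4-dimethyl-3-oxocyclohept-4-ene-1-carboxylate, via trifluoroacetyl ketone 8 (not isolated)
Conditions: LiN(SiMe3)2, THF, −78 °C; CF3CO2CH2CF3; then MeSO2N3, Et3N, H2O (1 equiv), MeCN, 25 °C
Reagents that add atoms: 2,2,2-trifluoroethyl trifluoroacetate, O=C(OCC(F)(F)F)C(F)(F)F (its acyl group stays only in 8); methanesulfonyl azide, CS(=O)(=O)N=[N+]=[N-]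
Why: Detrifluoroacetylative diazo transfer (a Regitz-type diazo transfer): the kinetic α′-enolate at C5 is trifluoroacetylated, and the sulfonyl azide then exchanges the acyl group for the diazo group at the only activated carbon.

Step 7
Reactants: 9 2-(trimethylsilyl)ethyl (1R)-2-diazo-1,4-dimethyl-3-oxocyclohept-4-ene-1-carboxylate
Product: 13 (3aR,7aS)-3a,7-dimethyl-3a,4,5,7a-tetrahydro-2-benzofuran-1,3-dione, via carboxylate salt 10 (not isolated), via ketene 11 (not isolated), via dienolate 12 (not isolated)
Conditions: Bu4NF (1.05 equiv), 4 Å sieves, THF, 0 °C; then hν (medium-pressure Hg lamp, Pyrex), −30 °C; then AcOH (1.1 equiv), −78 °C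
Reagents that add atoms: none
Why: Fluoride first frees the C19 carboxylate (ethene and Me3SiF leave), and light then expels N2 from the s-cis-locked cyclic diazo ketone while the vinyl carbon C10 shifts from the carbonyl carbon C6 to C5 (Wolff rearrangement), so that the seven-membered ring contracts to ring A and C6 leaves the ring as a ketene. The closest known reaction types are the photochemical Wolff ring contraction of cyclic α-diazo ketones, the formation of vinylketenes from α′-diazo enones and the addition of a carboxylate to a ketene to give an anhydride. The anhydride ring closes by 5-exo-dig attack of the carboxylate oxygen on the ketene carbon C6, which gives dienolate 12. C5 is the only new stereocentre and is fixed when acetic acid protonates 12 at its α-carbon: only the cis-fused anhydride is unstrained, so the proton should enter on the face that carries the C4 methyl group, which places C6 cis to C19. The step needs the Wolff shift to beat other carbene reactions (the ring holds the diazo ketone s-cis and C4 carries no hydrogen for a 1,2-hydride shift), internal capture to beat external nucleophiles (carboxylate and ketene sit on neighbouring carbons and the medium is kept dry), and α- rather than γ-protonation (kinetic quench at −78 °C).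

Step 8
Reactants: 13 (3aR,7aS)-3a,7-dimethyl-3a,4,5,7a-tetrahydro-2-benzofuran-1,3-dione
Product: 14 (3aR,7aS)-7-bromo-3a,7-dimethylhexahydro-2-benzofuran-1,3-dione (both C7 epimers)
Conditions: HBr (anhydrous, excess), CH2Cl2, −40 °C
Reagents that add atoms: hydrogen bromide, Br
Why: Markovnikov hydrobromination: protonation at C1 should give the tertiary C10 cation that bromide captures, the low temperature suppressing loss of the C5 proton; the configuration at C10 is irrelevant because step 15 passes through the planar radical.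

Step 9
Reactants: 15 pent-4-yn-1-ol
Product: 16 pent-4-ynal
Conditions: TEMPO (10 mol%), PhI(OAc)2 (1.1 equiv), CH2Cl2, 25 °C
Reagents that add atoms: none
Why: TEMPO-catalysed alcohol oxidation (oxoammonium pathway) should stop at the aldehyde and leave the alkyne alone.

Step 10
Reactants: 16 pent-4-ynal
Product: 17 2-methylidenepent-4-ynal
Conditions: aq. CH2O (37%), pyrrolidine (10 mol%), propanoic acid (10 mol%), i-PrOH, 45 °C
Reagents that add atoms: formaldehyde, C=O
Why: Amine-catalysed α-methylenation of an aldehyde (Mannich condensation then elimination) should give the 2-substituted acrolein.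

Step 11
Reactants: 18 but-3-en-2-one
Product: 19 2-{[tri(propan-2-yl)silyl]oxy}buta-1,3-diene
Conditions: i-Pr3SiOSO2CF3, Et3N, Et2O, 0 °C
Reagents that add atoms: triisopropylsilyl trifluoromethanesulfonate, CC(C)[Si](OS(=O)(=O)C(F)(F)F)(C(C)C)C(C)C
Why: Soft enolisation and O-silylation of the enone (silyl enol ether formation) should give the 2-silyloxy diene.

Step 12
Reactants: 17 2-methylidenepent-4-ynal; 19 2-{[tri(propan-2-yl)silyl]oxy}buta-1,3-diene
Product: 20 (1R)-1-(prop-2-yn-1-yl)-4-{[tri(propan-2-yl)silyl]oxy}cyclohex-3-ene-1-carbaldehyde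
Conditions: oxazaborolidinium bis(trifluoromethanesulfonyl)imide from α,α-diphenylprolinol, tri-o-tolylboroxine and (CF3SO2)2NH (20 mol%), CH2Cl2, −78 °C
Reagents that add atoms: none
Why: Catalytic asymmetric Diels–Alder reaction of a 2-substituted acrolein: the nucleophilic CH2 terminus of the silyloxy diene bonds to the acrolein β-carbon ("para" adduct, enol ether at C12=C13), and the chiral oxazaborolidinium ion bound to the formyl group shields one face of the dienophile, so C8 is set as (R) (catalyst antipode chosen accordingly).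

Step 13
Reactants: 20 (1R)-1-(prop-2-yn-1-yl)-4-{[tri(propan-2-yl)silyl]oxy}cyclohex-3-ene-1-carbaldehyde
Product: 21 (1R,5R)-6-methylidene-4-oxobicyclo[3.2.1]octane-1-carbaldehyde
Conditions: Ph3PAuCl (5 mol%), AgBF4 (5 mol%), CH2Cl2/MeOH (10:1), 25 °C
Reagents that add atoms: none
Why: Gold-catalysed 5-exo-dig carbocyclisation of a silyl enol ether onto a terminal alkyne (Conia-ene type) should form C13–C16 and the exocyclic methylene; C13 can only bond on the ring face that carries the propargyl group, so its configuration follows from C8.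

Step 14
Reactants: 21 (1R,5R)-6-methylidene-4-oxobicyclo[3.2.1]octane-1-carbaldehyde
Product: 22 (1R,5R)-6-methylidene-4-oxobicyclo[3.2.1]oct-2-ene-1-carbaldehyde
Conditions: IBX (2 equiv), DMSO, 65 °C
Reagents that add atoms: none
Why: IBX dehydrogenation: the ketone can enolise only toward C11 because C13 is a bridgehead, so the C9=C11 enone should form, and the aldehyde has no α-hydrogen.

Step 15
Reactants: 14 (3aR,7aS)-7-bromo-3a,7-dimethylhexahydro-2-benzofuran-1,3-dione; 22 (1R,5R)-6-methylidene-4-oxobicyclo[3.2.1]oct-2-ene-1-carbaldehyde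
Product: 23 (3aR,7S,7aS)-7-[(1R,2S,5R)-1-formyl-6-methylidene-4-oxobicyclo[3.2.1]octan-2-yl]-3a,7-dimethylhexahydro-2-benzofuran-1,3-dione
Conditions: Bu3SnH (1.3 equiv, syringe pump), AIBN (cat.), benzene, 80 °C
Reagents that add atoms: none
Why: Giese reaction (tin-hydride chain): the tertiary C10 radical should add to C9 on the enone face opposite the C15–C16 bridge and through its own face opposite the cis-fused anhydride ring, which sets C9 and the C10 quaternary centre.

Step 16
Reactants: 23 (3aR,7S,7aS)-7-[(1R,2S,5R)-1-formyl-6-methylidene-4-oxobicyclo[3.2.1]octan-2-yl]-3a,7-dimethylhexahydro-2-benzofuran-1,3-dione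
Product: 24 (1R,2S,3S)-3-[(1R,2S,5R)-1-formyl-6-methylidene-4-oxobicyclo[3.2.1]octan-2-yl]-1,3-dimethylcyclohexane-1,2-dicarboxylic acid
Conditions: THF/H2O (1:1), DMAP (10 mol%), 40 °C
Reagents that add atoms: water, O
Why: Hydrolysis of a cyclic anhydride by water should release the cis-diacid without touching any stereocentre.

**Compound list**

1 | 3-methylcyclohept-2-en-1-one | CC1=CC(=O)CCCC1 | starting material
2 | phenylboronic acid | OB(O)c1ccccc1 | starting material
3 | (3R)-3-methyl-3-phenylcycloheptan-1-one | C1CCC[C@@](C)(c2ccccc2)CC1=O | intermediate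
4 | (1R)-1-methyl-3-oxocycloheptane-1-carboxylic acid | C1CCC[C@@](C)(C(=O)O)CC1=O | intermediate
5 | 2-(trimethylsilyl)ethyl (1R)-1-methyl-3-oxocycloheptane-1-carboxylate | C1CCC[C@@](C)(C(=O)OCC[Si](C)(C)C)CC1=O | intermediate
6 | 2-(trimethylsilyl)ethyl (1R)-1,4-dimethyl-3-oxocycloheptane-1-carboxylate (both C4 epimers) | CC1CCC[C@@](C)(C(=O)OCC[Si](C)(C)C)CC1=O | intermediate
7 | 2-(trimethylsilyl)ethyl (1R)-1,4-dimethyl-3-oxocyclohept-4-ene-1-carboxylate | CC1=CCC[C@@](C)(C(=O)OCC[Si](C)(C)C)CC1=O | intermediate
8 | 2-(trimethylsilyl)ethyl (1R)-1,4-dimethyl-3-oxo-2-(trifluoroacetyl)cyclohept-4-ene-1-carboxylate (C2 epimers or enol) | CC1=CCC[C@@](C)(C(=O)OCC[Si](C)(C)C)C(C(=O)C(F)(F)F)C1=O | intermediate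
9 | 2-(trimethylsilyl)ethyl (1R)-2-diazo-1,4-dimethyl-3-oxocyclohept-4-ene-1-carboxylate | CC1=CCC[C@@](C)(C(=O)OCC[Si](C)(C)C)C(=[N+]=[N-])C1=O | intermediate
10 | tetrabutylammonium (1R)-2-diazo-1,4-dimethyl-3-oxocyclohept-4-ene-1-carboxylate | CC1=CCC[C@@](C)(C([O-])=O)C(=[N+]=[N-])C1=O.CCCC[N+](CCCC)(CCCC)CCCC | intermediate
11 | tetrabutylammonium (1R)-1,3-dimethyl-2-(oxomethylidene)cyclohex-3-ene-1-carboxylate | CC1=CCC[C@@](C)(C([O-])=O)C1=C=O.CCCC[N+](CCCC)(CCCC)CCCC | intermediate
12 | tetrabutylammonium (3aR)-3a,7-dimethyl-3-oxo-3,3a,4,5-tetrahydro-2-benzofuran-1-olate (dienolate of 13) | CC1=CCC[C@@]2(C)C(=O)OC([O-])=C12.CCCC[N+](CCCC)(CCCC)CCCC | intermediate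
13 | (3aR,7aS)-3a,7-dimethyl-3a,4,5,7a-tetrahydro-2-benzofuran-1,3-dione (cis-fused) | CC1=CCC[C@@](C)(C(=O)OC2=O)[C@H]12 | intermediate
14 | (3aR,7aS)-7-bromo-3a,7-dimethylhexahydro-2-benzofuran-1,3-dione (both C7 epimers) | CC1(Br)CCC[C@@](C)(C(=O)OC2=O)[C@H]12 | intermediate
15 | pent-4-yn-1-ol | C#CCCCO | starting material
16 | pent-4-ynal | C#CCCC=O | intermediate
17 | 2-methylidenepent-4-ynal | C#CCC(=C)C=O | intermediate
18 | but-3-en-2-one | CC(=O)C=C | starting material
19 | 2-{[tri(propan-2-yl)silyl]oxy}buta-1,3-diene | C=CC(=C)O[Si](C(C)C)(C(C)C)C(C)C | intermediate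
20 | (1R)-1-(prop-2-yn-1-yl)-4-{[tri(propan-2-yl)silyl]oxy}cyclohex-3-ene-1-carbaldehyde | C#CC[C@]1(C=O)CC=C(O[Si](C(C)C)(C(C)C)C(C)C)CC1 | intermediate
21 | (1R,5R)-6-methylidene-4-oxobicyclo[3.2.1]octane-1-carbaldehyde | C=C1C[C@]2(C=O)C[C@H]1C(=O)CC2 | intermediate
22 | (1R,5R)-6-methylidene-4-oxobicyclo[3.2.1]oct-2-ene-1-carbaldehyde | C=C1C[C@]2(C=O)C[C@H]1C(=O)C=C2 | intermediate
23 | (3aR,7S,7aS)-7-[(1R,2S,5R)-1-formyl-6-methylidene-4-oxobicyclo[3.2.1]octan-2-yl]-3a,7-dimethylhexahydro-2-benzofuran-1,3-dione | C=C1C[C@]2(C=O)C[C@H]1C(=O)C[C@H]2[C@]1(C)CCC[C@@](C)(C(=O)OC3=O)[C@H]13 | intermediate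
24 | (1R,2S,3S)-3-[(1R,2S,5R)-1-formyl-6-methylidene-4-oxobicyclo[3.2.1]octan-2-yl]-1,3-dimethylcyclohexane-1,2-dicarboxylic acid (CNP0320711.1) | C=C1C[C@]2(C=O)C[C@H]1C(=O)C[C@H]2[C@]1(C)CCC[C@@](C)(C(=O)O)[C@H]1C(=O)O | target

**Step count and risks**

Total step count: 16. Longest linear sequence: 10 steps (steps 1 to 8, then 15 and 16).

Steps most likely to fail:

Step 15. The tertiary radical may be reduced by the tin hydride, or the bromide may lose HBr, before the slow addition to the hindered β-carbon next to the quaternary bridgehead; facial selectivity at C10 may also be incomplete. The fallback sets out from 14 and 22 and returns to 23. The two partners would be joined by nickel-catalysed reductive conjugate addition (NiCl2(dme) 10 mol%, 4,4′,4″-tri-tert-butyl-2,2′:6′,2″-terpyridine, Mn powder, Et3SiCl, DMF, 25 °C). No hydride donor is present, and the enolate is held as the triethylsilyl enol ether of 23 F5. Mild hydrolysis of the silyl enol ether (aqueous citric acid, THF) should then give 23.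

Step 7. The dienolate may be protonated at its γ-carbon (conjugated, useless alkene), the ketene may be taken by adventitious water instead of the carboxylate, or the ring fusion may not form cleanly cis. The fallback sets out from 9 and returns to 13. The Wolff contraction would be run with external capture (hν, THF/H2O), which should give 2,6-dimethyl-6-{[2-(trimethylsilyl)ethoxy]carbonyl}cyclohex-2-ene-1-carboxylic acid F1. Bu4NF in THF would free (1R)-1,3-dimethylcyclohex-3-ene-1,2-dicarboxylic acid F2. Acetic anhydride at 80 °C would then close the ring; any trans-diacid should equilibrate through the enolisable mixed anhydride toward the cis-fused anhydride 13.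

Step 8. The C10 cation may lose the acidic C5 proton and give the conjugated alkene, or the bromide may revert on isolation. The fallback sets out from 13 (with 22) and returns to 23, so it replaces steps 8 and 15. The exocyclic methylene of 22 would be masked with dimethyldioxirane (acetone, 0 °C) as (1R,5R)-4-oxospiro[bicyclo[3.2.1]oct-2-ene-6,2′-oxirane]-1-carbaldehyde F3. Alkene 13 and F3 would be joined directly by iron-catalysed hydrogen-atom-transfer reductive olefin–enone coupling (Fe(acac)3, PhSi(Oi-Pr)H2, THF, 25 °C), which forms the same C10 radical without a cation and should give the epoxide of 23 F4. Deoxygenation with CH3ReO3 (5 mol%) and PPh3 in benzene would restore the methylene and give 23.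

Further compounds
F1 | step 7 | (6R)-2,6-dimethyl-6-{[2-(trimethylsilyl)ethoxy]carbonyl}cyclohex-2-ene-1-carboxylic acid (both C1 epimers) | CC1=CCC[C@@](C)(C(=O)OCC[Si](C)(C)C)C1C(=O)O
F2 | step 7 | (1R)-1,3-dimethylcyclohex-3-ene-1,2-dicarboxylic acid (both C2 epimers) | CC1=CCC[C@@](C)(C(=O)O)C1C(=O)O
F3 | step 8 | (1R,5R)-4-oxospiro[bicyclo[3.2.1]oct-2-ene-6,2′-oxirane]-1-carbaldehyde (either spiro epimer) | O1CC12C[C@]3(C=O)C[C@H]2C(=O)C=C3
F4 | step 8 | spiro-epoxide of 23 at C16–C17 | O1CC12C[C@]3(C=O)C[C@H]2C(=O)C[C@H]3[C@]2(C)CCC[C@@](C)(C(=O)OC4=O)[C@H]24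
F5 | step 15 | triethylsilyl enol ether (C11=C12) of 23 | C=C1C[C@]2(C=O)C[C@H]1C(O[Si](CC)(CC)CC)=C[C@H]2[C@]1(C)CCC[C@@](C)(C(=O)OC3=O)[C@H]13
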